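**Plan**
- Cuts, in retrosynthetic order: the enal and the C3–CH2OH group go back to two methyl esters. Then the C2–C3 bond of the dihydrofuran ring is cut, then the O1–C2 benzyl ether bond, the C3a–C3 bond and the side-chain C=C. What remains is 5-hydroxyvanillin (the C2 aryl ring) and 5-iodovanillin (the benzofuran arene with O1, 7-OMe, a C3a–I handle and C5–CHO already in place).
- Enabling feature: C2 is a CH bound both to ring oxygen O1 and to the trioxygenated phenyl ring, so in the ring-opened form it is a doubly activated OCH2Ar group. C3 sits on C3a, ortho to C7a–O1, and bears a carbon that can be an ester, so C3 can be a donor/acceptor carbene placed 1,5 to that C–H.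
- Forward order: both benzene rings are bought. They are joined through O1 (Mitsunobu), the side chain is grown (Wittig), and C3 is attached to C3a (Negishi–Reformatsky) and diazotised. The dihydrofuran, the only ring to be made, is closed last by Rh(II) C–H insertion.
- Stereochemistry: C2 (R) comes from the chiral dirhodium catalyst, which selects one enantiotopic benzylic hydrogen. C3 forms cis in the same event and is then relayed from C2 to trans by thermodynamic ester epimerisation. The E alkene comes from the stabilised ylide.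
- End game: global DIBAL-H reduction, MnO2 oxidation of the cinnamyl alcohol only, buffered fluoride desilylation.

Key step: step 7

Assumption: the 2R sense of induction of Rh2(S-PTTL)4 is assigned by analogy with simpler 2-(benzyloxy)aryl diazoacetates. The catalyst from (R)-tert-leucine is equally accessible should the opposite sense apply.

**Step 1**
Reactants: 1 3,4-dihydroxy-5-methoxybenzaldehyde (5-hydroxyvanillin)
Product: 2 3,4-bis(tert-butyldimethylsilyloxy)-5-methoxybenzaldehyde
Conditions: TBSCl (2.5 equiv), imidazole (5 equiv), DMF, rt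
Reagents that add atoms: tert-butyldimethylsilyl chloride, CC(C)(C)[Si](C)(C)Cl
Why: Standard imidazole-promoted silylation of phenols caps both catechol oxygens as ethers that are inert to carbenes and can be removed at the end with fluoride, without acid, strong base or hydrogen.

**Step 2**
Reactants: 2 3,4-bis(tert-butyldimethylsilyloxy)-5-methoxybenzaldehyde
Product: 3 [3,4-bis(tert-butyldimethylsilyloxy)-5-methoxyphenyl]methanol
Conditions: NaBH4, THF/MeOH, 0 °C, short reaction time
Reagents that add atoms: none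
Why: Borohydride reduction of an aryl aldehyde, run cold and briefly so that alkoxide does not attack the aryl silyl ethers.

**Step 3**
Reactants: 3 [3,4-bis(tert-butyldimethylsilyloxy)-5-methoxyphenyl]methanol; 4 4-hydroxy-3-iodo-5-methoxybenzaldehyde (5-iodovanillin)
Product: 5 4-{[3,4-bis(tert-butyldimethylsilyloxy)-5-methoxyphenyl]methoxy}-3-iodo-5-methoxybenzaldehyde
Conditions: PPh3, DIAD, THF, 0 °C to rt
Reagents that add atoms: none
Why: Mitsunobu etherification, in which the acidic phenol of 4 (ortho I, para CHO) protonates the betaine and displaces the primary benzylic oxyphosphonium ion, while the neutral medium spares the aryl silyl ethers that a carbonate-mediated benzylation would endanger.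

**Step 4**
Reactants: 5 4-{[3,4-bis(tert-butyldimethylsilyloxy)-5-methoxyphenyl]methoxy}-3-iodo-5-methoxybenzaldehyde
Product: 6 methyl (E)-3-(4-{[3,4-bis(tert-butyldimethylsilyloxy)-5-methoxyphenyl]methoxy}-3-iodo-5-methoxyphenyl)prop-2-enoate
Conditions: Ph3P=CHCO2Me, toluene, 80 °C
Reagents that add atoms: methyl (triphenylphosphoranylidene)acetate, COC(=O)C=P(c1ccccc1)(c1ccccc1)c1ccccc1
Why: Wittig olefination with a stabilised ylide gives the E-cinnamate, which masks the future enal in a form inert to zinc enolates, diazo transfer and electrophilic carbenes.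

**Step 5**
Reactants: 6 methyl (E)-3-(4-{[3,4-bis(tert-butyldimethylsilyloxy)-5-methoxyphenyl]methoxy}-3-iodo-5-methoxyphenyl)prop-2-enoate
Product: 7 methyl (E)-3-[4-{[3,4-bis(tert-butyldimethylsilyloxy)-5-methoxyphenyl]methoxy}-3-methoxy-5-(2-methoxy-2-oxoethyl)phenyl]prop-2-enoate
Conditions: BrZnCH2CO2Me (from BrCH2CO2Me and activated Zn, THF), Pd(dba)2 (2 mol %), XPhos (4 mol %), THF, rt to 45 °C
Reagents that add atoms: methyl bromoacetate, COC(=O)CBr (used as its zinc reagent, COC(=O)C[Zn]Br)
Why: Palladium-catalysed Negishi-type α-arylation with a Reformatsky reagent, where oxidative addition into the C–I bond is easy and the barely basic zinc enolate leaves the cinnamate, the silyl ethers and the benzyl ether untouched.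

**Step 6**
Reactants: 7 methyl (E)-3-[4-{[3,4-bis(tert-butyldimethylsilyloxy)-5-methoxyphenyl]methoxy}-3-methoxy-5-(2-methoxy-2-oxoethyl)phenyl]prop-2-enoate
Product: 8 methyl (E)-3-[4-{[3,4-bis(tert-butyldimethylsilyloxy)-5-methoxyphenyl]methoxy}-3-(1-diazo-2-methoxy-2-oxoethyl)-5-methoxyphenyl]prop-2-enoate
Conditions: p-ABSA, DBU, dry MeCN, 0 °C to rt
Reagents that add atoms: 4-acetamidobenzenesulfonyl azide (p-ABSA), CC(=O)Nc1ccc(cc1)S(=O)(=O)N=[N+]=[N-]
Why: Regitz diazo transfer, in which DBU deprotonates only the doubly activated ArCH2CO2Me position and the enolate takes N2 from the sulfonyl azide, the standard access to aryldiazoacetates.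

**Step 7**
Reactants: 8 methyl (E)-3-[4-{[3,4-bis(tert-butyldimethylsilyloxy)-5-methoxyphenyl]methoxy}-3-(1-diazo-2-methoxy-2-oxoethyl)-5-methoxyphenyl]prop-2-enoate
Product: 9 methyl (2R,3S)-2-[3,4-bis(tert-butyldimethylsilyloxy)-5-methoxyphenyl]-7-methoxy-5-[(E)-3-methoxy-3-oxoprop-1-enyl]-2,3-dihydro-1-benzofuran-3-carboxylate (2,3-cis)
Conditions: Rh2(S-PTTL)4 (1 mol %), toluene, −60 °C
Reagents that add atoms: none
Why: Rh2(S-PTTL)4 expels N2 from 8 to give an electrophilic donor/acceptor rhodium carbene at the future C3, which inserts into one C–H bond of the neighbouring OCH2Ar group through a concerted, asynchronous three-centre transition state with hydride-transfer character, forming the C2–C3 bond. The closest known reaction type is the enantioselective intramolecular C–H insertion of methyl 2-(benzyloxy)aryl diazoacetates with N-phthaloyl amino acid dirhodium carboxylates, which gives cis-2-aryl-2,3-dihydrobenzofuran-3-carboxylates. The dihydrofuran ring closes in the 1,5-insertion mode (C3, C3a, C7a, O1 and C2 become the five ring atoms), this being the only C–H within reach of a five-membered transition state, whereas attack on O1 would need a four-membered oxonium ylide and attack on the pendant arene a seven-membered ring. C2 is controlled by the catalyst, whose phthalimido wall around the carbene allows only one of the two enantiotopic benzylic hydrogens to be presented (expected 2R with the S ligand), and the insertion goes with retention at that carbon. C3 is controlled in the same transition state relative to C2, since the aryl group on the reacting carbon points away from the catalyst face and so ends on the side of the ester, giving the kinetic 2,3-cis (3S) product that step 8 corrects. The step needs chemoselectivity for this C–H over the cinnamate C=C, the OMe and silyl C–H bonds and carbene dimerisation, which is secured by the double activation of the C–H by O1 and the electron-rich aryl ring, by the electron-poor alkene, by the 7-OMe group that twists the OCH2Ar unit out of the ring plane towards the carbene, and by the low temperature.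

**Step 8**
Reactants: 9 methyl (2R,3S)-2-[3,4-bis(tert-butyldimethylsilyloxy)-5-methoxyphenyl]-7-methoxy-5-[(E)-3-methoxy-3-oxoprop-1-enyl]-2,3-dihydro-1-benzofuran-3-carboxylate
Product: 10 methyl (2R,3R)-2-[3,4-bis(tert-butyldimethylsilyloxy)-5-methoxyphenyl]-7-methoxy-5-[(E)-3-methoxy-3-oxoprop-1-enyl]-2,3-dihydro-1-benzofuran-3-carboxylate (2,3-trans)
Conditions: DBU (1 equiv), dry toluene, 50 °C
Reagents that add atoms: none
Why: Thermodynamic epimerisation α to the ester through reversible enolisation of the benzylic C3–H places the ester trans to the C2 aryl group, while C2 is untouched because the C2–O1 bond lies near the nodal plane of the enolate (the reverse of a 5-endo-trig closure), so β-elimination is slow, and the anhydrous amidine spares the aryl silyl ethers.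

**Step 9**
Reactants: 10 methyl (2R,3R)-2-[3,4-bis(tert-butyldimethylsilyloxy)-5-methoxyphenyl]-7-methoxy-5-[(E)-3-methoxy-3-oxoprop-1-enyl]-2,3-dihydro-1-benzofuran-3-carboxylate
Product: 11 (E)-3-{(2R,3S)-2-[3,4-bis(tert-butyldimethylsilyloxy)-5-methoxyphenyl]-3-(hydroxymethyl)-7-methoxy-2,3-dihydro-1-benzofuran-5-yl}prop-2-en-1-ol
Conditions: DIBAL-H (6 equiv), CH2Cl2, −78 to 0 °C; aq. Rochelle salt
Reagents that add atoms: none
Why: DIBAL-H ester reduction takes the cinnamate by clean 1,2-reduction to the cinnamyl alcohol and the C3 ester to CH2OH without touching the silyl ethers or either stereocentre (the C3 descriptor changes to S only through the CIP ranking).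

**Step 10**
Reactants: 11 (E)-3-{(2R,3S)-2-[3,4-bis(tert-butyldimethylsilyloxy)-5-methoxyphenyl]-3-(hydroxymethyl)-7-methoxy-2,3-dihydro-1-benzofuran-5-yl}prop-2-en-1-ol
Product: 12 (E)-3-{(2R,3S)-2-[3,4-bis(tert-butyldimethylsilyloxy)-5-methoxyphenyl]-3-(hydroxymethyl)-7-methoxy-2,3-dihydro-1-benzofuran-5-yl}prop-2-enal
Conditions: activated MnO2 (excess), CH2Cl2, rt
Reagents that add atoms: none
Why: MnO2 oxidation is chemoselective for allylic and benzylic carbinols, so only the cinnamyl alcohol becomes the E-enal and the saturated C3–CH2OH remains.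

**Step 11**
Reactants: 12 (E)-3-{(2R,3S)-2-[3,4-bis(tert-butyldimethylsilyloxy)-5-methoxyphenyl]-3-(hydroxymethyl)-7-methoxy-2,3-dihydro-1-benzofuran-5-yl}prop-2-enal
Product: 13 cassyformin, (E)-3-[(2R,3S)-2-(3,4-dihydroxy-5-methoxyphenyl)-3-(hydroxymethyl)-7-methoxy-2,3-dihydro-1-benzofuran-5-yl]prop-2-enal
Conditions: TBAF (2.2 equiv), AcOH (2.5 equiv), THF, 0 °C, argon
Reagents that add atoms: none
Why: Fluoride-mediated desilylation of aryl silyl ethers, buffered with acetic acid and run under argon, frees the catechol without base-induced oxidation, enal addition or acid ionisation of the benzylic C2–O1 bond.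

**Compound list**
1 | 3,4-dihydroxy-5-methoxybenzaldehyde (5-hydroxyvanillin) | COc1cc(C=O)cc(O)c1O | starting material
2 | 3,4-bis(tert-butyldimethylsilyloxy)-5-methoxybenzaldehyde | COc1cc(C=O)cc(O[Si](C)(C)C(C)(C)C)c1O[Si](C)(C)C(C)(C)C | intermediate
3 | [3,4-bis(tert-butyldimethylsilyloxy)-5-methoxyphenyl]methanol | COc1cc(CO)cc(O[Si](C)(C)C(C)(C)C)c1O[Si](C)(C)C(C)(C)C | intermediate
4 | 4-hydroxy-3-iodo-5-methoxybenzaldehyde (5-iodovanillin) | COc1cc(C=O)cc(I)c1O | starting material
5 | 4-{[3,4-bis(tert-butyldimethylsilyloxy)-5-methoxyphenyl]methoxy}-3-iodo-5-methoxybenzaldehyde | COc1cc(COc2c(I)cc(C=O)cc2OC)cc(O[Si](C)(C)C(C)(C)C)c1O[Si](C)(C)C(C)(C)C | intermediate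
6 | methyl (E)-3-(4-{[3,4-bis(tert-butyldimethylsilyloxy)-5-methoxyphenyl]methoxy}-3-iodo-5-methoxyphenyl)prop-2-enoate | COc1cc(COc2c(I)cc(/C=C/C(=O)OC)cc2OC)cc(O[Si](C)(C)C(C)(C)C)c1O[Si](C)(C)C(C)(C)C | intermediate
7 | methyl (E)-3-[4-{[3,4-bis(tert-butyldimethylsilyloxy)-5-methoxyphenyl]methoxy}-3-methoxy-5-(2-methoxy-2-oxoethyl)phenyl]prop-2-enoate | COc1cc(COc2c(CC(=O)OC)cc(/C=C/C(=O)OC)cc2OC)cc(O[Si](C)(C)C(C)(C)C)c1O[Si](C)(C)C(C)(C)C | intermediate
8 | methyl (E)-3-[4-{[3,4-bis(tert-butyldimethylsilyloxy)-5-methoxyphenyl]methoxy}-3-(1-diazo-2-methoxy-2-oxoethyl)-5-methoxyphenyl]prop-2-enoate | COc1cc(COc2c(C(=[N+]=[N-])C(=O)OC)cc(/C=C/C(=O)OC)cc2OC)cc(O[Si](C)(C)C(C)(C)C)c1O[Si](C)(C)C(C)(C)C | intermediate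
9 | methyl (2R,3S)-2-[3,4-bis(tert-butyldimethylsilyloxy)-5-methoxyphenyl]-7-methoxy-5-[(E)-3-methoxy-3-oxoprop-1-enyl]-2,3-dihydro-1-benzofuran-3-carboxylate (cis) | COc1cc([C@@H]2Oc3c(OC)cc(/C=C/C(=O)OC)cc3[C@@H]2C(=O)OC)cc(O[Si](C)(C)C(C)(C)C)c1O[Si](C)(C)C(C)(C)C | intermediate
10 | methyl (2R,3R)-2-[3,4-bis(tert-butyldimethylsilyloxy)-5-methoxyphenyl]-7-methoxy-5-[(E)-3-methoxy-3-oxoprop-1-enyl]-2,3-dihydro-1-benzofuran-3-carboxylate (trans) | COc1cc([C@@H]2Oc3c(OC)cc(/C=C/C(=O)OC)cc3[C@H]2C(=O)OC)cc(O[Si](C)(C)C(C)(C)C)c1O[Si](C)(C)C(C)(C)C | intermediate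
11 | (E)-3-{(2R,3S)-2-[3,4-bis(tert-butyldimethylsilyloxy)-5-methoxyphenyl]-3-(hydroxymethyl)-7-methoxy-2,3-dihydro-1-benzofuran-5-yl}prop-2-en-1-ol | COc1cc([C@@H]2Oc3c(OC)cc(/C=C/CO)cc3[C@H]2CO)cc(O[Si](C)(C)C(C)(C)C)c1O[Si](C)(C)C(C)(C)C | intermediate
12 | (E)-3-{(2R,3S)-2-[3,4-bis(tert-butyldimethylsilyloxy)-5-methoxyphenyl]-3-(hydroxymethyl)-7-methoxy-2,3-dihydro-1-benzofuran-5-yl}prop-2-enal | COc1cc([C@@H]2Oc3c(OC)cc(/C=C/C=O)cc3[C@H]2CO)cc(O[Si](C)(C)C(C)(C)C)c1O[Si](C)(C)C(C)(C)C | intermediate
13 | cassyformin, (E)-3-[(2R,3S)-2-(3,4-dihydroxy-5-methoxyphenyl)-3-(hydroxymethyl)-7-methoxy-2,3-dihydro-1-benzofuran-5-yl]prop-2-enal | COc1cc([C@@H]2Oc3c(OC)cc(/C=C/C=O)cc3[C@H]2CO)cc(O)c1O | target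

**Step count**
Total step count: 11. Longest linear sequence: 11 steps (from 1; 9 steps from 4).

**Steps most likely to fail**

Step 7.
- What may go wrong: with so electron-rich a benzylic position, hydride transfer may run ahead of C–C bond formation. The ion pair could then relax before it collapses, and both the facial selectivity and the cis/trans control would erode. The crowded 1,2,3-trisubstituted ether may also fit the catalyst pocket poorly.
- Fallback: stereocontrol is moved to a covalently bound ester auxiliary matched with a prolinate catalyst, a known variant of this insertion that leads directly to the trans series. It sets out from 6 and comes back at 11.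
- (R)-2-Hydroxy-1-(pyrrolidin-1-yl)propan-1-one is acylated with bromoacetyl bromide (pyridine, CH2Cl2, 0 °C) to the auxiliary bromoacetate F1. Its zinc reagent is coupled with 6 as in step 5 to give the auxiliary arylacetate F2. Diazo transfer as in step 6 gives the auxiliary diazoacetate F3.
- Rh2(DOSP)4 (the enantiomer matched to the auxiliary) in CH2Cl2 should convert this into the trans auxiliary ester F4, from which minor diastereomers can be removed by chromatography. DIBAL-H as in step 9 cleaves both esters and gives 11, so step 8 is bypassed.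
- The auxiliary is drawn in the series expected by analogy to give 2R,3R, and the matched catalyst is assigned by a test reaction. Both antipodes of each are available.

Step 8.
- What may go wrong: deprotonation of the ester by the amidine may be so slow that other processes compete. These are attack on the aryl silyl ethers and β-elimination of O1 from the enolate, which would open the ring and lose C2.
- Fallback: the epimerisation is moved to the aldehyde oxidation level, where a tertiary amine suffices. It sets out from 9 and comes back at 12.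
- DIBAL-H reduces 9 to the cis diol F5. Parikh–Doering oxidation (SO3·pyridine, DMSO, Et3N, CH2Cl2, 0 °C to rt) takes both carbinols to the cis dialdehyde F6. Its C3–H is now α to a formyl group and benzylic, so it is exchanged by the triethylamine present and the trans dialdehyde F7 should accumulate.
- NaBH4 in CH2Cl2/MeOH at −78 °C then reduces the saturated aldehyde in preference to the p-alkoxycinnamaldehyde, a vinylogous and much less electrophilic carbonyl group. This gives 12.

Step 5.
- What may go wrong: transmetalation at the palladium centre next to the bulky benzyloxy group may be slow, so that protodeiodination and self-condensation of the zinc enolate take over.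
- Fallback: C3 is brought in through an electrophile at the ketone level, and the diazo group is made by sulfinate elimination instead of diazo transfer. It sets out from 6 and comes back at 8.
- Iodine–magnesium exchange (i-PrMgCl·LiCl, THF, −40 °C), helped by the ortho ether oxygen, gives the arylmagnesium chloride F8. This is added to excess dimethyl oxalate at −78 °C to give the aryl glyoxylate F9. Condensation with tosylhydrazine (THF, 50 °C) gives the tosylhydrazone F10.
- Et3N or DBU in CH2Cl2 at rt eliminates toluenesulfinate (Bamford–Stevens type) and gives 8, so step 6 is bypassed as well.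

**Further compounds**
F1 | step 7 | (R)-1-oxo-1-(pyrrolidin-1-yl)propan-2-yl 2-bromoacetate | BrCC(=O)O[C@H](C)C(=O)N1CCCC1
F2 | step 7 | methyl (E)-3-[4-{[3,4-bis(tert-butyldimethylsilyloxy)-5-methoxyphenyl]methoxy}-3-methoxy-5-(2-oxo-2-{[(R)-1-oxo-1-(pyrrolidin-1-yl)propan-2-yl]oxy}ethyl)phenyl]prop-2-enoate | COc1cc(COc2c(CC(=O)O[C@H](C)C(=O)N3CCCC3)cc(/C=C/C(=O)OC)cc2OC)cc(O[Si](C)(C)C(C)(C)C)c1O[Si](C)(C)C(C)(C)C
F3 | step 7 | the α-diazo derivative of F2 | COc1cc(COc2c(C(=[N+]=[N-])C(=O)O[C@H](C)C(=O)N3CCCC3)cc(/C=C/C(=O)OC)cc2OC)cc(O[Si](C)(C)C(C)(C)C)c1O[Si](C)(C)C(C)(C)C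
F4 | step 7 | (R)-1-oxo-1-(pyrrolidin-1-yl)propan-2-yl (2R,3R)-2-[3,4-bis(tert-butyldimethylsilyloxy)-5-methoxyphenyl]-7-methoxy-5-[(E)-3-methoxy-3-oxoprop-1-enyl]-2,3-dihydro-1-benzofuran-3-carboxylate (trans) | COc1cc([C@@H]2Oc3c(OC)cc(/C=C/C(=O)OC)cc3[C@H]2C(=O)O[C@H](C)C(=O)N4CCCC4)cc(O[Si](C)(C)C(C)(C)C)c1O[Si](C)(C)C(C)(C)C
F5 | step 8 | (E)-3-{(2R,3R)-2-[3,4-bis(tert-butyldimethylsilyloxy)-5-methoxyphenyl]-3-(hydroxymethyl)-7-methoxy-2,3-dihydro-1-benzofuran-5-yl}prop-2-en-1-ol (cis) | COc1cc([C@@H]2Oc3c(OC)cc(/C=C/CO)cc3[C@@H]2CO)cc(O[Si](C)(C)C(C)(C)C)c1O[Si](C)(C)C(C)(C)C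
F6 | step 8 | (2R,3S)-2-[3,4-bis(tert-butyldimethylsilyloxy)-5-methoxyphenyl]-7-methoxy-5-[(E)-3-oxoprop-1-enyl]-2,3-dihydro-1-benzofuran-3-carbaldehyde (cis) | COc1cc([C@@H]2Oc3c(OC)cc(/C=C/C=O)cc3[C@@H]2C=O)cc(O[Si](C)(C)C(C)(C)C)c1O[Si](C)(C)C(C)(C)C
F7 | step 8 | (2R,3R)-2-[3,4-bis(tert-butyldimethylsilyloxy)-5-methoxyphenyl]-7-methoxy-5-[(E)-3-oxoprop-1-enyl]-2,3-dihydro-1-benzofuran-3-carbaldehyde (trans) | COc1cc([C@@H]2Oc3c(OC)cc(/C=C/C=O)cc3[C@H]2C=O)cc(O[Si](C)(C)C(C)(C)C)c1O[Si](C)(C)C(C)(C)C
F8 | step 5 | arylmagnesium chloride derived from 6 (MgCl in place of I) | COc1cc(COc2c([Mg]Cl)cc(/C=C/C(=O)OC)cc2OC)cc(O[Si](C)(C)C(C)(C)C)c1O[Si](C)(C)C(C)(C)C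
F9 | step 5 | methyl (E)-3-[4-{[3,4-bis(tert-butyldimethylsilyloxy)-5-methoxyphenyl]methoxy}-3-methoxy-5-(2-methoxy-2-oxoacetyl)phenyl]prop-2-enoate | COc1cc(COc2c(C(=O)C(=O)OC)cc(/C=C/C(=O)OC)cc2OC)cc(O[Si](C)(C)C(C)(C)C)c1O[Si](C)(C)C(C)(C)C
F10 | step 5 | tosylhydrazone of F9 | COc1cc(COc2c(C(=NNS(=O)(=O)c3ccc(C)cc3)C(=O)OC)cc(/C=C/C(=O)OC)cc2OC)cc(O[Si](C)(C)C(C)(C)C)c1O[Si](C)(C)C(C)(C)C
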